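## Structural features

The target is a 1,2-dioxolane-3-acetic acid: a five-membered cyclic peroxide (O1–O2–C3–C4–C5) in which C3 and C5 are both fully substituted and C4 is a methylene. C3 carries a methyl group and the CH2CO2H arm (C2, C1). C5 carries a methyl group and a twelve-carbon chain (C6–C17) that is methyl-branched at C7, one CH2 away from the ring, and ends in an (E,E)-phenylbutadiene (C14=C15–C16=C17–Ph). There are three stereocentres and no two are adjacent: C3 (S) and C5 (R) hold the two ring methyls trans to one another, and C7 (R) stands 1,3 to C5. The fragile groups are the O–O bond (reductants, phosphines, low-valent metals, strong Lewis acids), the β-peroxy ester or acid (an enolate can expel the peroxide oxygen and open the ring) and the phenyl diene (radicals, O2, boranes). The real difficulty is stereochemical: two oxygenated quaternary centres separated by a CH2, with no neighbouring group to relay configuration, and a ring whose absolute sense must be matched to the remote C7. The key step exploits the C3–C4–C5 unit: it is the three-carbon ring of a 1,2-dimethyl-1-vinylcyclopropane in which the C3–C5 bond is replaced by an O–O unit from dioxygen, and the vinyl group left on C3 is C2–C1 of the acid arm.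

## Logic of the disconnections

23 ⇒ 22. The acyl C–O bond of a methyl ester is cut. The acid stays masked through the base-mediated chain-end steps and the ester gives a last, easily purified neutral compound. The forward demand is a hydrolysis that spares the β-peroxy ester and the diene.

22 ⇒ 20 + 21. The C14=C15 bond is cut. This removes the whole phenyl diene, which would not survive selenyl radicals, O2 or a borane, and leaves a saturated chain ending in an aldehyde; 21 brings C15–C17 and the phenyl ring. The forward step must be E-selective and must not enolise the ester.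

20 ⇒ 19 ⇒ 18 ⇒ 17 ⇒ 15 ⇒ 13. No skeletal bond is cut. C14 is taken back to a silyl-protected alcohol and C1 from acid to alcohol to the terminal carbon of a vinyl group, so the only bond formed here is C1–O. The vinyl group is what the ring-forming step leaves on C3. The forward demands are an anti-Markovnikov hydration and two oxidations that leave the O–O bond alone, with C1 oxidised while C14 is still protected.

13 ⇒ 12. C5–O and O–C3 are cut and C3–C5 is reconnected. Both oxygenated quaternary centres and the peroxide disappear in one operation, both oxygens come from O2, and 12 has no heteroatom on its ring. The forward step needs the three-membered ring to open towards C5 and the peroxyl radical to close before it abstracts hydrogen. The price is that neither new centre is controlled, so 13 must be separated from its isomers. Three points are tuned without touching the disconnection: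
- 12 is carried as an unassigned mixture of ring isomers, since both ring centres are erased.
- The silyl ether is kept as the chromophore for that separation.
- A selenyl chain carrier is chosen because 12 has no radical-stabilising group.

12 ⇒ 11 ⇒ 10 ⇒ 9. The C1=C2 bond is cut (methylenation of an aldehyde), then the two bonds from C4 to C3 and to C5 (methylene transfer to a tetrasubstituted alkene). The C2 hydroxyl of 9 directs the zinc carbenoid, and 9 is acyclic. The forward demand is cyclopropanation of a hindered but electron-rich alkene; its facial and geometric outcome is irrelevant.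

9 ⇒ 8 ⇒ 6 + 7. The C3=C5 bond is cut. This bond is made only to be broken again in step 9: it places C3, with its methyl and the C2 handle, next to C5 so that one CH2 can bridge them. 7 supplies C2, C3 and the C3 methyl, and 6 is a simple methyl ketone. The forward demand is olefination of a ketone to a tetrasubstituted alkene, with no need for geometric control.

6 ⇒ 5. The C7–CH3 bond is cut. This is the only stereocentre made by asymmetric catalysis, and 5 is achiral. High enantioselectivity is needed, because every later isomer problem is compounded by any C7 epimer.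

5 ⇒ 2 + 3, 2 ⇒ 1. The C6=C7 bond is cut, the C7 aldehyde is traced to an alcohol, and the Si–O bond is cut. 3 brings C5, C6 and the C5 methyl; 1 is C7–C14. The only demand is monoprotection of a symmetrical diol.

## Other disconnections considered

Alternative 1: The cut is the O–C5 bond alone. Forward, the tertiary hydroperoxide A1 (C3 already bears methyl, the ester arm and OOH; C5 is the inner carbon of a 1,1-disubstituted alkene) is treated with N-iodosuccinimide. The iodonium ion is opened by the hydroperoxide at the more substituted carbon in a 5-exo closure to give the iodomethyl dioxolane A2, whose C–I bond must then be reduced to reach 18.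
- In favour: the acetate arm is present from the start, so the three steps that turn vinyl into ester are not needed. C3 could in principle be brought in as one enantiomer, leaving only C5 to sort (two isomers instead of four). On the isomer count it is the better plan.
- Against: no reliable asymmetric entry to a tertiary β-hydroperoxy ester such as A1 is at hand (substitution at a tertiary carbinol by H2O2 passes through a cation). A1 can fragment under acid or base. The closure must tell CH2I from a CH2R arm at C5 and should be no more selective than the radical closure.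
- The deiodination is the weak point. A radical on the CH2 next to C5 is a β-peroxyalkyl radical that can collapse to an epoxide with O–O cleavage, and hydride displacement at this neopentyl-type iodide is slow.
- Comparison: equal or better in structure control, similar in step count, weaker in mechanism at the last step. The chosen plan passes through the same kind of β-peroxyalkyl radical but gives it a faster exit (loss of PhSe•).

Alternative 2: The cut is O–C3, made with inversion. In A3 a tertiary hydroperoxide at C5 is tethered to a 2,2-disubstituted oxetane whose quaternary carbon is C3. Under catalytic TMSOTf the hydroperoxide attacks that carbon from the rear (5-exo-tet) and gives A4, which is the same compound as 15.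
- In favour: C3 is set stereospecifically from an oxetane that can be made enantioenriched (asymmetric epoxidation of a trisubstituted allylic alcohol, hydride opening to the 1,3-diol, ring closure). The absolute sense of the ring then no longer rests on separating ring-enantiomeric partners. The product is already at the alcohol level, so no borane meets the peroxide. On both counts it is better than the chosen plan.
- Against: the C5 hydroperoxide must be installed without control (for example by Co(acac)2-catalysed hydroperoxysilylation of a 1,1-disubstituted alkene), so two C5 epimers remain. A3 needs a clearly longer linear sequence than 12. A Lewis acid next to a free tertiary hydroperoxide invites ionisation and carbon-to-oxygen migration, and any SN1 leakage at the quaternary oxetane carbon erodes the inversion.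
- Comparison: better in structure control (two isomers, the ring sense fixed), polar and stereospecific against radical and unselective, poorer in step economy before the ring. Material throughput after separation could well be equal or higher.

Alternative 3: The cut is C3–C4 together with O–C5. The silylperoxy ketal A5 is ionised by SnCl4 to a peroxycarbenium ion centred on C3. The 1,1-disubstituted alkene A6 (one methylenation from 6) attacks through its CH2, and the silylperoxy oxygen closes on the tertiary C5 cation to give A7; methanolysis of the acetate would give 15.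
- In favour: it is the most convergent plan. Ring assembly takes two steps from 6 plus one to reach 15, against seven in the chosen route; on step economy it is clearly better.
- Stereochemically it is the equal of the chosen plan and not better: neither C3 nor C5 is controlled and four isomers are to be expected.
- Against: the cationic intermediate has exits that the radical lacks (proton loss from the tertiary cation, capture by chloride). The silyl ether and the tertiary C–O bonds of the product sit in a strong Lewis acid. A hydroperoxy ketal must be prepared and handled, whereas the chosen plan draws both oxygens from O2 under neutral conditions at the moment the ring forms.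
- Comparison: equal in structure control, stepwise cationic against radical chain, superior in step count. The chosen plan is preferred only for the mildness and atom source of its ring-forming step.

Key step: step 9

Remarks before the steps:
- Assumption: the ferrocenyl diphosphine antipode named in step 3 is taken to deliver the methyl group to the enone face that gives 7R. If the sense is the opposite, the mirror-image ligand is used and nothing else changes.
- The structures of 12 and 13 agree atom for atom with the target (ring 3S,5R with trans methyls, 7R); no structure needed correction. The descriptor at C3 reads S in 13, R in 14 and 15, and S again from 16 on, through priority changes only; the arrangement in space stays the same.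
- All peroxide-containing compounds (13 onwards) are to be handled on small scale, cold and behind a shield.

## Steps

Step 1
Reactants: 1 octane-1,8-diol
Product: 2 8-[(tert-butyldiphenylsilyl)oxy]octan-1-ol
Conditions: NaH (1.0 equiv), THF, 0 °C → rt; then t-BuPh2SiCl (1.0 equiv), rt
Reagents that add atoms: tert-butyl(chloro)diphenylsilane, CC(C)(C)[Si](Cl)(c1ccccc1)c1ccccc1
Why: Monosilylation of a symmetrical diol through its monosodium alkoxide, which is silylated faster than diol or product; bis-ether and diol are removed by chromatography, and the silyl group serves as UV handle for all later separations.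

Step 2
Reactants: 2 8-[(tert-butyldiphenylsilyl)oxy]octan-1-ol, 3 1-(triphenylphosphoranylidene)propan-2-one
Product: 5 (3E)-11-[(tert-butyldiphenylsilyl)oxy]undec-3-en-2-one, via aldehyde 4 (not isolated)
Conditions: 2,2,6,6-tetramethylpiperidin-1-oxyl (TEMPO, 10 mol %), PhI(OAc)2 (1.1 equiv), CH2Cl2, rt; then 3 (1.5 equiv), rt → 40 °C
Reagents that add atoms: none
Why: Nitroxyl-catalysed oxidation stops at the aldehyde in dry CH2Cl2 and the stabilised ylide tolerates the acetic acid formed, so the Wittig reaction can follow in the same flask; stabilised ylides give the E-enone (C6=C7).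

Step 3
Reactants: 5 (3E)-11-[(tert-butyldiphenylsilyl)oxy]undec-3-en-2-one
Product: 6 (4R)-11-[(tert-butyldiphenylsilyl)oxy]-4-methylundecan-2-one
Conditions: MeMgBr (1.2 equiv), CuBr·SMe2 (5 mol %), (R)-1-[(SP)-2-(diphenylphosphino)ferrocenyl]ethyldicyclohexylphosphine (6 mol %), t-BuOMe, −75 °C; aq. NH4Cl
Reagents that add atoms: methylmagnesium bromide, C[Mg]Br
Why: Copper-catalysed asymmetric conjugate addition of a Grignard reagent to a linear (E)-alk-3-en-2-one, a substrate class suited to ferrocenyl diphosphine ligands with MeMgBr; the ligand alone decides the face at C7 (catalyst control) and the low temperature suppresses 1,2-addition.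

Step 4
Reactants: 6 (4R)-11-[(tert-butyldiphenylsilyl)oxy]-4-methylundecan-2-one, 7 triethyl 2-phosphonopropionate
Product: 8 ethyl (5R)-12-[(tert-butyldiphenylsilyl)oxy]-2,3,5-trimethyldodec-2-enoate (E/Z mixture)
Conditions: 7 (3 equiv), NaH (2.8 equiv), DME, 0 °C → reflux
Reagents that add atoms: none
Why: Horner–Wadsworth–Emmons olefination of a methyl ketone to a tetrasubstituted enoate, slow but established with excess phosphonate anion at reflux; the geometry is irrelevant because both alkene carbons become ring carbons that are erased in step 9, and C7, β to the carbonyl, cannot epimerise.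

Step 5
Reactants: 8 ethyl (5R)-12-[(tert-butyldiphenylsilyl)oxy]-2,3,5-trimethyldodec-2-enoate
Product: 9 (5R)-12-[(tert-butyldiphenylsilyl)oxy]-2,3,5-trimethyldodec-2-en-1-ol (E/Z mixture)
Conditions: i-Bu2AlH (2.5 equiv), CH2Cl2, −78 → 0 °C; aq. potassium sodium tartrate
Reagents that add atoms: none
Why: 1,2-Reduction of an α,β-unsaturated ester to the allylic alcohol by an aluminium hydride; the tetrasubstituted alkene resists conjugate reduction and the silyl ether is inert.

Step 6
Reactants: 9 (5R)-12-[(tert-butyldiphenylsilyl)oxy]-2,3,5-trimethyldodec-2-en-1-ol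
Product: 10 {2-[(2R)-9-[(tert-butyldiphenylsilyl)oxy]-2-methylnonyl]-1,2-dimethylcyclopropyl}methanol (mixture of ring diastereomers)
Conditions: Et2Zn (2.5 equiv), CH2I2 (5 equiv), CH2Cl2, −10 °C → rt; aq. NH4Cl
Reagents that add atoms: diiodomethane, ICI
Why: Simmons–Smith cyclopropanation (Furukawa variant): the zinc alkoxide directs and accelerates methylene transfer to the electron-rich tetrasubstituted alkene, stereospecifically with respect to alkene geometry; the ring diastereomers are carried on together.

Step 7
Reactants: 10 {2-[(2R)-9-[(tert-butyldiphenylsilyl)oxy]-2-methylnonyl]-1,2-dimethylcyclopropyl}methanol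
Product: 11 2-[(2R)-9-[(tert-butyldiphenylsilyl)oxy]-2-methylnonyl]-1,2-dimethylcyclopropane-1-carbaldehyde (mixture of ring diastereomers)
Conditions: Dess–Martin periodinane (1.3 equiv), NaHCO3, CH2Cl2, 0 °C → rt
Reagents that add atoms: none
Why: Dess–Martin oxidation of a neopentyl-type primary alcohol; the aldehyde has no α-hydrogen, and the bicarbonate buffer keeps acid away from the cyclopropylcarbinyl system.

Step 8
Reactants: 11 2-[(2R)-9-[(tert-butyldiphenylsilyl)oxy]-2-methylnonyl]-1,2-dimethylcyclopropane-1-carbaldehyde
Product: 12 tert-butyl{[(8R)-9-(2-ethenyl-1,2-dimethylcyclopropyl)-8-methylnonyl]oxy}diphenylsilane (mixture of ring diastereomers)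
Conditions: Ph3PCH3Br (1.5 equiv), KOt-Bu (1.4 equiv), THF, 0 °C → rt
Reagents that add atoms: methyltriphenylphosphonium bromide, C[P+](c1ccccc1)(c1ccccc1)c1ccccc1.[Br-]
Why: Wittig methylenation; the hindered but non-enolisable aldehyde reacts cleanly with the small unstabilised ylide.

Step 9
Reactants: 12 tert-butyl{[(8R)-9-(2-ethenyl-1,2-dimethylcyclopropyl)-8-methylnonyl]oxy}diphenylsilane
Product: 13 (3S,5R)-3-ethenyl-3,5-dimethyl-5-[(2R)-9-[(tert-butyldiphenylsilyl)oxy]-2-methylnonyl]-1,2-dioxolane
Conditions: O2 (1 atm), PhSeSePh (0.2 equiv), 2,2'-azobis(2-methylpropionitrile) (AIBN, 0.1 equiv), hν (sunlamp), MeCN/PhH 4:1, 0 °C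
Reagents that add atoms: dioxygen, O=O
Why: PhSe• (from the diselenide under light, AIBN as initiator) adds reversibly to the CH2 terminus of the vinyl group, and the cyclopropylcarbinyl radical opens by cleavage of the bond between the two fully substituted ring carbons, giving the tertiary C5 radical and an allyl selenide with a C2=C3 alkene. O2 captures the C5 radical (C5–O), the peroxyl radical closes on C3 in a 5-exo-trig mode (O–C3), and β-scission returns PhSe• and the vinyl group, so a catalytic amount of diselenide carries the chain. The closest known reaction type is the thiyl- or selenyl-radical-catalysed oxygenation of vinylcyclopropanes to 3-vinyl-1,2-dioxolanes; the selenyl carrier is preferred here because 12 has no radical-stabilising group and loss of PhSe• should outrun both O2 capture at C2 and the epoxide-forming collapse of the β-peroxyalkyl radical. The step needs regioselective ring opening, which the substrate secures (tertiary against primary radical), and closure ahead of hydrogen abstraction, which the absence of any thiol or other hydrogen donor secures. C5 is set when O2 meets the planar tertiary radical, with only the 1,3-related C7 centre as a bias, and C3 is set in the chair-like closure, where methyl and the CH2R arm on C5 differ too little to favour one chair. No useful selectivity is therefore expected: all four C3/C5 combinations should form, the cis-dimethyl pair is to be removed by flash chromatography, and the (3S,5R) isomer is to be taken from the trans pair by preparative HPLC with the silyl group as chromophore. Both cyclopropane centres are erased, so the isomer mixture of 12 converges.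

Step 10
Reactants: 13 (3S,5R)-3-ethenyl-3,5-dimethyl-5-[(2R)-9-[(tert-butyldiphenylsilyl)oxy]-2-methylnonyl]-1,2-dioxolane
Product: 15 2-[(3R,5R)-3,5-dimethyl-5-[(2R)-9-[(tert-butyldiphenylsilyl)oxy]-2-methylnonyl]-1,2-dioxolan-3-yl]ethan-1-ol, via B-alkyl-9-BBN adduct 14 (not isolated)
Conditions: 9-BBN (1.5 equiv), THF, 0 °C → rt; then NaBO3·4H2O, THF/H2O, rt
Reagents that add atoms: 9-borabicyclo[3.3.1]nonane, B1C2CCCC1CCC2 (boron unit of 14 only); sodium perborate, [Na+].[O-]OB=O (hydroxyl oxygen of 15)
Why: Hydroboration–oxidation: the bulky dialkylborane places boron on the terminal carbon of a vinyl group attached to a quaternary carbon, and perborate oxidises C–B with retention; di-tert-alkyl peroxides are the least reactive peroxides towards dialkylboranes and alkaline peroxy reagents at or below room temperature, and 14 is oxidised at once.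

Step 11
Reactants: 15 2-[(3R,5R)-3,5-dimethyl-5-[(2R)-9-[(tert-butyldiphenylsilyl)oxy]-2-methylnonyl]-1,2-dioxolan-3-yl]ethan-1-ol
Product: 17 2-[(3S,5R)-3,5-dimethyl-5-[(2R)-9-[(tert-butyldiphenylsilyl)oxy]-2-methylnonyl]-1,2-dioxolan-3-yl]acetic acid, via aldehyde 16 (not isolated)
Conditions: TEMPO (2,2,6,6-tetramethylpiperidin-1-oxyl, 20 mol %), PhI(OAc)2 (2.2 equiv), MeCN/H2O 1:1, rt
Reagents that add atoms: water, O
Why: Nitroxyl-catalysed oxidation in aqueous acetonitrile takes the primary alcohol through the aldehyde and its hydrate to the acid; the oxoammonium oxidant attacks neither the O–O bond nor the silyl ether.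

Step 12
Reactants: 17 2-[(3S,5R)-3,5-dimethyl-5-[(2R)-9-[(tert-butyldiphenylsilyl)oxy]-2-methylnonyl]-1,2-dioxolan-3-yl]acetic acid
Product: 18 methyl 2-[(3S,5R)-3,5-dimethyl-5-[(2R)-9-[(tert-butyldiphenylsilyl)oxy]-2-methylnonyl]-1,2-dioxolan-3-yl]acetate
Conditions: Me3SiCHN2 (1.5 equiv), PhMe/MeOH 4:1, 0 °C
Reagents that add atoms: trimethylsilyldiazomethane, C[Si](C)(C)C=[N+]=[N-]
Why: O-Methylation of the carboxylic acid by a diazoalkane under neutral conditions; the ester masks the acid for the next three steps and offers a neutral compound for a further check of isomeric purity.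

Step 13
Reactants: 18 methyl 2-[(3S,5R)-3,5-dimethyl-5-[(2R)-9-[(tert-butyldiphenylsilyl)oxy]-2-methylnonyl]-1,2-dioxolan-3-yl]acetate
Product: 19 methyl 2-[(3S,5R)-5-[(2R)-9-hydroxy-2-methylnonyl]-3,5-dimethyl-1,2-dioxolan-3-yl]acetate
Conditions: HF·pyridine, pyridine/THF, 0 °C → rt
Reagents that add atoms: none
Why: Fluoride cleavage of the Si–O bond under weakly acidic conditions; chosen over a basic fluoride source, which could enolise the β-peroxy ester.

Step 14
Reactants: 19 methyl 2-[(3S,5R)-5-[(2R)-9-hydroxy-2-methylnonyl]-3,5-dimethyl-1,2-dioxolan-3-yl]acetate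
Product: 20 methyl 2-[(3S,5R)-3,5-dimethyl-5-[(2R)-2-methyl-9-oxononyl]-1,2-dioxolan-3-yl]acetate
Conditions: Dess–Martin periodinane (1.3 equiv), NaHCO3, CH2Cl2, 0 °C → rt
Reagents that add atoms: none
Why: Dess–Martin oxidation of an unhindered primary alcohol to the aldehyde, buffered, without over-oxidation and without action on the O–O bond.

Step 15
Reactants: 20 methyl 2-[(3S,5R)-3,5-dimethyl-5-[(2R)-2-methyl-9-oxononyl]-1,2-dioxolan-3-yl]acetate, 21 diethyl [(2E)-3-phenylprop-2-en-1-yl]phosphonate
Product: 22 methyl 2-[(3S,5R)-3,5-dimethyl-5-[(2R,9E,11E)-2-methyl-12-phenyldodeca-9,11-dien-1-yl]-1,2-dioxolan-3-yl]acetate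
Conditions: 21 (1.6 equiv), LiN(SiMe3)2 (1.5 equiv), THF, −78 °C; then 20, −78 °C → rt
Reagents that add atoms: none
Why: Horner–Wadsworth–Emmons reaction of a lithiated allylic phosphonate, which attacks through its α-carbon and should give the new C14=C15 bond mainly E while the reagent's own alkene stays E; the stabilised anion is too weak a base to enolise the ester, the slight excess of phosphonate over amide leaves no free base, and a minor 14Z isomer is to be removed at this ester stage.

Step 16
Reactants: 22 methyl 2-[(3S,5R)-3,5-dimethyl-5-[(2R,9E,11E)-2-methyl-12-phenyldodeca-9,11-dien-1-yl]-1,2-dioxolan-3-yl]acetate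
Product: 23 2-[(3S,5R)-3,5-dimethyl-5-[(2R,9E,11E)-2-methyl-12-phenyldodeca-9,11-dien-1-yl]-1,2-dioxolan-3-yl]acetic acid
Conditions: LiOH·H2O (3 equiv), THF/MeOH/H2O 3:1:1, 0 °C → rt; then 1 M HCl to pH 3
Reagents that add atoms: lithium hydroxide, [Li+].[OH-]
Why: Saponification by hydroxide attack at the ester carbonyl; once the carboxylate has formed, enolisation, the entry to β-elimination of the peroxide, is shut off, and mild acidification frees the acid without touching diene or peroxide.

## Compound list

1 | octane-1,8-diol | OCCCCCCCCO | starting material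
2 | 8-[(tert-butyldiphenylsilyl)oxy]octan-1-ol | OCCCCCCCCO[Si](c1ccccc1)(c1ccccc1)C(C)(C)C | intermediate
3 | 1-(triphenylphosphoranylidene)propan-2-one | CC(=O)C=P(c1ccccc1)(c1ccccc1)c1ccccc1 | starting material
4 | 8-[(tert-butyldiphenylsilyl)oxy]octanal | O=CCCCCCCCO[Si](c1ccccc1)(c1ccccc1)C(C)(C)C | intermediate
5 | (3E)-11-[(tert-butyldiphenylsilyl)oxy]undec-3-en-2-one | CC(=O)/C=C/CCCCCCCO[Si](c1ccccc1)(c1ccccc1)C(C)(C)C | intermediate
6 | (4R)-11-[(tert-butyldiphenylsilyl)oxy]-4-methylundecan-2-one | C[C@H](CCCCCCCO[Si](c1ccccc1)(c1ccccc1)C(C)(C)C)CC(C)=O | intermediate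
7 | triethyl 2-phosphonopropionate | CCOC(=O)C(C)P(=O)(OCC)OCC | starting material
8 | ethyl (5R)-12-[(tert-butyldiphenylsilyl)oxy]-2,3,5-trimethyldodec-2-enoate (E/Z mixture) | C[C@H](CCCCCCCO[Si](c1ccccc1)(c1ccccc1)C(C)(C)C)CC(C)=C(C)C(=O)OCC | intermediate
9 | (5R)-12-[(tert-butyldiphenylsilyl)oxy]-2,3,5-trimethyldodec-2-en-1-ol (E/Z mixture) | C[C@H](CCCCCCCO[Si](c1ccccc1)(c1ccccc1)C(C)(C)C)CC(C)=C(C)CO | intermediate
10 | {2-[(2R)-9-[(tert-butyldiphenylsilyl)oxy]-2-methylnonyl]-1,2-dimethylcyclopropyl}methanol (ring diastereomers) | C[C@H](CCCCCCCO[Si](c1ccccc1)(c1ccccc1)C(C)(C)C)CC1(C)CC1(C)CO | intermediate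
11 | 2-[(2R)-9-[(tert-butyldiphenylsilyl)oxy]-2-methylnonyl]-1,2-dimethylcyclopropane-1-carbaldehyde (ring diastereomers) | C[C@H](CCCCCCCO[Si](c1ccccc1)(c1ccccc1)C(C)(C)C)CC1(C)CC1(C)C=O | intermediate
12 | tert-butyl{[(8R)-9-(2-ethenyl-1,2-dimethylcyclopropyl)-8-methylnonyl]oxy}diphenylsilane (ring diastereomers) | C[C@H](CCCCCCCO[Si](c1ccccc1)(c1ccccc1)C(C)(C)C)CC1(C)CC1(C)C=C | intermediate
13 | (3S,5R)-3-ethenyl-3,5-dimethyl-5-[(2R)-9-[(tert-butyldiphenylsilyl)oxy]-2-methylnonyl]-1,2-dioxolane | C[C@H](CCCCCCCO[Si](c1ccccc1)(c1ccccc1)C(C)(C)C)C[C@]1(C)C[C@@](C)(C=C)OO1 | intermediate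
14 | 9-{2-[(3R,5R)-3,5-dimethyl-5-[(2R)-9-[(tert-butyldiphenylsilyl)oxy]-2-methylnonyl]-1,2-dioxolan-3-yl]ethyl}-9-borabicyclo[3.3.1]nonane | C[C@H](CCCCCCCO[Si](c1ccccc1)(c1ccccc1)C(C)(C)C)C[C@]1(C)C[C@@](C)(CCB2C3CCCC2CCC3)OO1 | intermediate
15 | 2-[(3R,5R)-3,5-dimethyl-5-[(2R)-9-[(tert-butyldiphenylsilyl)oxy]-2-methylnonyl]-1,2-dioxolan-3-yl]ethan-1-ol | C[C@H](CCCCCCCO[Si](c1ccccc1)(c1ccccc1)C(C)(C)C)C[C@]1(C)C[C@@](C)(CCO)OO1 | intermediate
16 | 2-[(3S,5R)-3,5-dimethyl-5-[(2R)-9-[(tert-butyldiphenylsilyl)oxy]-2-methylnonyl]-1,2-dioxolan-3-yl]acetaldehyde | C[C@H](CCCCCCCO[Si](c1ccccc1)(c1ccccc1)C(C)(C)C)C[C@]1(C)C[C@@](C)(CC=O)OO1 | intermediate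
17 | 2-[(3S,5R)-3,5-dimethyl-5-[(2R)-9-[(tert-butyldiphenylsilyl)oxy]-2-methylnonyl]-1,2-dioxolan-3-yl]acetic acid | C[C@H](CCCCCCCO[Si](c1ccccc1)(c1ccccc1)C(C)(C)C)C[C@]1(C)C[C@@](C)(CC(=O)O)OO1 | intermediate
18 | methyl 2-[(3S,5R)-3,5-dimethyl-5-[(2R)-9-[(tert-butyldiphenylsilyl)oxy]-2-methylnonyl]-1,2-dioxolan-3-yl]acetate | C[C@H](CCCCCCCO[Si](c1ccccc1)(c1ccccc1)C(C)(C)C)C[C@]1(C)C[C@@](C)(CC(=O)OC)OO1 | intermediate
19 | methyl 2-[(3S,5R)-5-[(2R)-9-hydroxy-2-methylnonyl]-3,5-dimethyl-1,2-dioxolan-3-yl]acetate | C[C@H](CCCCCCCO)C[C@]1(C)C[C@@](C)(CC(=O)OC)OO1 | intermediate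
20 | methyl 2-[(3S,5R)-3,5-dimethyl-5-[(2R)-2-methyl-9-oxononyl]-1,2-dioxolan-3-yl]acetate | C[C@H](CCCCCCC=O)C[C@]1(C)C[C@@](C)(CC(=O)OC)OO1 | intermediate
21 | diethyl [(2E)-3-phenylprop-2-en-1-yl]phosphonate | CCOP(=O)(C/C=C/c1ccccc1)OCC | starting material
22 | methyl 2-[(3S,5R)-3,5-dimethyl-5-[(2R,9E,11E)-2-methyl-12-phenyldodeca-9,11-dien-1-yl]-1,2-dioxolan-3-yl]acetate | C[C@H](CCCCCC/C=C/C=C/c1ccccc1)C[C@]1(C)C[C@@](C)(CC(=O)OC)OO1 | intermediate
23 | 2-[(3S,5R)-3,5-dimethyl-5-[(2R,9E,11E)-2-methyl-12-phenyldodeca-9,11-dien-1-yl]-1,2-dioxolan-3-yl]acetic acid | C[C@H](CCCCCC/C=C/C=C/c1ccccc1)C[C@]1(C)C[C@@](C)(CC(=O)O)OO1 | target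

## Step count and least certain steps

Total: 16 steps. Longest linear sequence: 16 steps (from 1; 3, 7 and 21 are purchased).

**Step 9 (key step).** The most likely failure is poor facial discrimination at both new centres (O2 capture at C5 and the 5-exo closure at C3), with the wanted isomer a minor part of four and co-eluting with its ring-inverted trans partner, which differs only in its relation to C7. Fallback (resolution through covalent diastereomers in place of direct chromatography):
- It sets out from 15 obtained as the unresolved trans pair, with steps 9 and 10 run without the HPLC separation.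
- The pair is acylated with (S)-2-methoxy-2-phenylacetic acid (N,N'-dicyclohexylcarbodiimide, cat. 4-dimethylaminopyridine, CH2Cl2, 0 °C) to give the 2-(dioxolan-3-yl)ethyl (S)-O-methylmandelate F1 and its ring isomer. These carry a stereocentre much closer to the ring than C7 and are separated by chromatography or crystallisation.
- Methanolysis (K2CO3, MeOH, rt) returns to the route at 15 as one isomer.

**Step 10.** The most likely failure is loss of the O–O bond to boron. This could be hydride reduction by B–H, or boron-to-oxygen migration once the organoborane sits three atoms from O2. A third path is boron on C2 followed by β-elimination of the peroxy oxygen. Fallback (carbon-by-carbon rebuilding without any borane):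
- It sets out from 13. Ozonolysis (O3, CH2Cl2, −78 °C; Me2S, not a phosphine) gives the dioxolane-3-carbaldehyde F2.
- Wittig reaction with methoxymethylenetriphenylphosphorane (from the phosphonium chloride and KN(SiMe3)2, THF, 0 °C) gives the 3-(2-methoxyethenyl)dioxolane F3.
- Dilute aqueous HCl in THF at 0 °C hydrolyses the enol ether to 16. Pinnick oxidation (NaClO2, NaH2PO4, 2-methylbut-2-ene, t-BuOH/H2O) returns to the route at 17.

**Step 4.** The most likely failure is slow, reversible addition of the hindered phosphonate anion to an enolisable methyl ketone (low conversion, self-condensation of 6), together with base-mediated deconjugation of 8. Fallback (a smaller, more nucleophilic nitrile-stabilised carbanion and a different oxidation-state sequence):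
- It sets out from 6. Diethyl (1-cyanoethyl)phosphonate and NaH in THF give the 2,3,5-trimethyldodec-2-enenitrile F4 (E/Z mixture).
- i-Bu2AlH (1.1 equiv, PhMe, −78 °C) and hydrolysis of the imine give the 2,3,5-trimethyldodec-2-enal F5.
- NaBH4 with CeCl3·7H2O in MeOH at 0 °C returns to the route at 9.

**Step 16.** The most likely failure is slow hydroxide attack at the neopentyl-type ester, leaving time for enolisation and β-elimination of the peroxide oxygen with ring opening. Fallback (endgame on the free acid, with no ester to cleave):
- It sets out from 17. HF·pyridine in THF gives the hydroxy acid F6.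
- Dess–Martin periodinane in CH2Cl2 gives the oxo acid F7.
- Olefination with excess lithiated 21 (2.5 equiv 21, 2.4 equiv LiN(SiMe3)2, THF, −78 °C → rt; the first equivalent forms the carboxylate, which cannot enolise) and acidic work-up return to the route at 23.

## Further compounds

F1 | step 9 | 2-[(3R,5R)-3,5-dimethyl-5-[(2R)-9-[(tert-butyldiphenylsilyl)oxy]-2-methylnonyl]-1,2-dioxolan-3-yl]ethyl (2S)-2-methoxy-2-phenylacetate | C[C@H](CCCCCCCO[Si](c1ccccc1)(c1ccccc1)C(C)(C)C)C[C@]1(C)C[C@@](C)(CCOC(=O)[C@@H](OC)c2ccccc2)OO1
F2 | step 10 | (3S,5R)-3,5-dimethyl-5-[(2R)-9-[(tert-butyldiphenylsilyl)oxy]-2-methylnonyl]-1,2-dioxolane-3-carbaldehyde | C[C@H](CCCCCCCO[Si](c1ccccc1)(c1ccccc1)C(C)(C)C)C[C@]1(C)C[C@@](C)(C=O)OO1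
F3 | step 10 | (3S,5R)-3-(2-methoxyethenyl)-3,5-dimethyl-5-[(2R)-9-[(tert-butyldiphenylsilyl)oxy]-2-methylnonyl]-1,2-dioxolane (E/Z mixture) | C[C@H](CCCCCCCO[Si](c1ccccc1)(c1ccccc1)C(C)(C)C)C[C@]1(C)C[C@@](C)(C=COC)OO1
F4 | step 4 | (5R)-12-[(tert-butyldiphenylsilyl)oxy]-2,3,5-trimethyldodec-2-enenitrile (E/Z mixture) | C[C@H](CCCCCCCO[Si](c1ccccc1)(c1ccccc1)C(C)(C)C)CC(C)=C(C)C#N
F5 | step 4 | (5R)-12-[(tert-butyldiphenylsilyl)oxy]-2,3,5-trimethyldodec-2-enal (E/Z mixture) | C[C@H](CCCCCCCO[Si](c1ccccc1)(c1ccccc1)C(C)(C)C)CC(C)=C(C)C=O
F6 | step 16 | 2-[(3S,5R)-5-[(2R)-9-hydroxy-2-methylnonyl]-3,5-dimethyl-1,2-dioxolan-3-yl]acetic acid | C[C@H](CCCCCCCO)C[C@]1(C)C[C@@](C)(CC(=O)O)OO1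
F7 | step 16 | 2-[(3S,5R)-3,5-dimethyl-5-[(2R)-2-methyl-9-oxononyl]-1,2-dioxolan-3-yl]acetic acid | C[C@H](CCCCCCC=O)C[C@]1(C)C[C@@](C)(CC(=O)O)OO1
A1 | alternative 1 | methyl (3S,7R)-14-[(tert-butyldiphenylsilyl)oxy]-3-hydroperoxy-3,7-dimethyl-5-methylidenetetradecanoate | C[C@H](CCCCCCCO[Si](c1ccccc1)(c1ccccc1)C(C)(C)C)CC(=C)C[C@@](C)(CC(=O)OC)OO
A2 | alternative 1 | methyl 2-[(3S,5R)-5-(iodomethyl)-3-methyl-5-[(2R)-9-[(tert-butyldiphenylsilyl)oxy]-2-methylnonyl]-1,2-dioxolan-3-yl]acetate | C[C@H](CCCCCCCO[Si](c1ccccc1)(c1ccccc1)C(C)(C)C)C[C@]1(CI)C[C@@](C)(CC(=O)OC)OO1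
A3 | alternative 2 | (2S)-2-[(2R,4R)-11-[(tert-butyldiphenylsilyl)oxy]-2-hydroperoxy-2,4-dimethylundecyl]-2-methyloxetane | C[C@H](CCCCCCCO[Si](c1ccccc1)(c1ccccc1)C(C)(C)C)C[C@](OO)(C)C[C@]1(C)CCO1
A4 | alternative 2 | 2-[(3R,5R)-3,5-dimethyl-5-[(2R)-9-[(tert-butyldiphenylsilyl)oxy]-2-methylnonyl]-1,2-dioxolan-3-yl]ethan-1-ol (identical with 15) | C[C@H](CCCCCCCO[Si](c1ccccc1)(c1ccccc1)C(C)(C)C)C[C@]1(C)C[C@@](C)(CCO)OO1
A5 | alternative 3 | 3-methoxy-3-[(triethylsilyl)peroxy]butyl acetate (racemic) | CC(=O)OCCC(C)(OC)OO[Si](CC)(CC)CC
A6 | alternative 3 | tert-butyl{[(8R)-8,10-dimethylundec-10-en-1-yl]oxy}diphenylsilane | C[C@H](CCCCCCCO[Si](c1ccccc1)(c1ccccc1)C(C)(C)C)CC(C)=C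
A7 | alternative 3 | 2-[(3R,5R)-3,5-dimethyl-5-[(2R)-9-[(tert-butyldiphenylsilyl)oxy]-2-methylnonyl]-1,2-dioxolan-3-yl]ethyl acetate | C[C@H](CCCCCCCO[Si](c1ccccc1)(c1ccccc1)C(C)(C)C)C[C@]1(C)C[C@@](C)(CCOC(C)=O)OO1
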